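At rest over its crystals, the solution in this flask cannot hold dissolved target above 2.0 mM.

    substrate ⇌ target (K1 = 0.096, k1 = 0.0084 s⁻¹)
    crystals ⇌ target, rate k2*(cs2 - [target]) while solid is left; crystals form when [target] > cs2 (cs2 = 2.0 mM, k2 = 0.050 s⁻¹)
    target ⇌ isomer of the product A (K3 = 2.3, k3 = 0.077 s⁻¹)
    target ⇌ isomer of the product B (K4 = 2.1, k4 = 0.0053 s⁻¹)
    isomer of the product A ⇌ substrate (k5 = 0.097 s⁻¹)

substrate 0.14 M; time 12 h

* the state of affairs at 12 h: stopped, and by what, or still going (all of the substrate has reacted / forward and back rates have come level / it is still moving)
* conversion of substrate at 12 h
* amount of target at 12 h, in percent of the substrate charged
* amount of isomer of the product A at 12 h, in percent of the substrate charged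
* amount of target if the flask were left three thousand times as long, in percent of the substrate charged

- target is meant together with its crystals
- solid, in amounts per volume of the solution: crystals
- the reaction counts as stopped when no species that holds the substrate changes by six tenths of a point or more over the second half of the time
- run time (flask): 12 h

1. I turn the question round: what must be true of the numbers for this flask to end with no crystals? Its charge must fit into the solution with dissolved target, T, no higher than 2.0 mM.

2. The steps in solution have time to balance. The longest relaxation half-life on hand, 1.48 min, is short against 12 h, so I reckon from the equilibrium constants (thermodynamic control).

3. With T at 2.0 mM, substrate is T divided by 0.096, which is 20.83 mM. Isomer of the product A is T times 2.3, or 4.60 mM, and isomer of the product B is T times 2.1, or 4.20 mM. Together with T and substrate they make 31.63 mM. I call this R, the room: the charge the solution carries at balance with T at its solubility.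

4. The zero of my scale is a charge equal to R, where crystals are just about to appear. This flask's charge over R is 4.43, above the 1 of that zero, so I expect crystals at the end, though none were charged.

5. I commit to this: forward and back rates level, crystals 77.4%, target with its crystals 78.8%, conversion 85.1%, isomer of the product A 3.29%.

6. The forecast says forward and back rates have come level, with conversion 85.1%, target 78.8%, isomer of the product A 3.29% and 78.8% on very long standing, since “the solution cannot hold all the charge”.

7. The simulation gives forward and back rates have come level, with conversion 85.1%, target 78.8%, isomer of the product A 3.29% and 78.8% on very long standing.

   This flask has come to rest. Nine tenths of its conversion is in by 0.190 h, and over the second half of the time the largest change of a share is 0 percentage points. Ten times the time changes nothing I can read: at 120 h conversion is 85.1%, target 78.8% and isomer of the product A 3.29%. Crystals stand at 77.4% then, as at 77.4% at 12.0 h, which is the part of the charge above R.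

8. In the neighbour flask with 0.035 M of substrate, charge over R is 1.11, close to the zero, so R leaves 9.63% of that charge as crystals and puts 59.5% in substrate. The run of that neighbour gives crystals 9.62% and substrate 59.5%.

The numbers of this flask are made up, and the outcome is calculated.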